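Early on, Saturday's run at −25 °C climbs slowly, reaching 9.6% after 50.0 min. Thursday's flask at −20 °C already reads 20.9% at 3.00 h, and from 6.00 h to 40.0 h its 4 readings lie flat within the scatter.

all flasks: substrate 0.54 M

| flask | first nucleophile | second nucleophile | temperature | remark | time |
|---|---|---|---|---|---|
| Thursday's | 2 equiv | 2.5 equiv | −20 °C | the very flask that is asked about, followed so far |  |
| Saturday's | 3 equiv | 2.5 equiv | −25 °C | run made earlier |  |
| flask | 2.00 equiv | 2.50 equiv | −20 °C |  | 40 h |

- Thursday's (time / h: target / %): 3.00: 20.9; 6.00: 22.0; 12.0: 23.2; 20.0: 22.1; 40.0: 23.6
- Saturday's (time / min: target / %): 4.00: 0.5; 12.0: 1.7; 20.0: 3.9; 30.0: 5.3; 50.0: 9.6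

(standard deviation of a reading: 0.5 percentage points)

- removed target is counted in

- blue: change nothing and wait 3.0 d more
- violet: at 40 h take out 90% of the target then present, then wait 3.0 d
- grey: at 40 h raise the temperature by 10 K, then wait 3.0 d

* target, in percent of the substrate first charged, at 40 h
* the remedy with the largest gain of target, or "none" below 2 percentage points (blue / violet / grey / none)
* target present, with what was taken out counted in, in percent of the substrate first charged, after blue
* target present, with what was taken out counted in, in percent of the substrate first charged, after violet

The mean of those flat readings, y = 22.7%, stands for the target at the asked time, with a standard error of 0.25 percentage points. The share of the charge outside target divided by the share in it is 3.40, or 0.532 decades: this rest odds r carries the reckoning.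

Violet takes out 90% of the target and counts it in, so the count after the wait can be bracketed. From above, the charge itself caps it at 100%. Tighter: if the whole rest stands in equilibrium with target (thermodynamic control), r returns, the remaining pool regrows one part in r plus one as target, and the count reaches 38.5%. From below: if the rest is a dead sink, nothing regrows and the count stays at y. The wait of 3.0 d is far longer than the 6.00 h by which Thursday's flask had flattened, so time does not stand in the way of the top. Blue, on flat readings, stays at y. Grey gets no bound tighter than the charge: the earlier runs stand at −20 °C and −25 °C, and grey goes 10 K up from −20 °C.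

The forecast gives 22.8% now, 23% after blue and 37% after violet, which lies inside the bracket and below its top; it picks violet and adds “Grey cannot be quantified from these runs”.

The flask gives 22.6%, 22.6% after blue and 38.1% after violet, inside the bracket; the best remedy is grey, gaining 29 points against violet's 16 points.

    substrate → intermediate (k = 0.00670 min⁻¹, Ea = 86.0 kJ mol⁻¹)
    first nucleophile + intermediate → target (k = 0.240 M⁻¹ min⁻¹, Ea = 63.0 kJ mol⁻¹)
    second nucleophile + intermediate → other capture product (k = 0.00760 M⁻¹ min⁻¹, Ea = 51.0 kJ mol⁻¹)
    target ⇌ isomer of the product (K = 3.20, k = 0.0240 min⁻¹, Ea = 74.0 kJ mol⁻¹, ΔH = −74.0 kJ mol⁻¹)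
    (constants at −20 °C)

At 40.0 h the rest of this flask is 72.3% isomer of the product and 5.05% other capture product. Grey's count of 51.6% puts r at 0.939, so 10 K lowers the odds by 0.559 decades.

In the neighbour flask with 0.800 equiv of first nucleophile, other capture product stands at 23.5% at 40.0 h. Thursday's r, whose rest still holds Thursday's other capture product, applied to the remaining pool of the neighbour flask gives 17.4% target, and the computed neighbour flask gives 18.2% target.

(The data stem from a simulated flask with constants of no real substance, and the scatter is random.)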